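## Retrosynthetic overview

1. The target comes from hydrogenolysis of its ring A benzyl ether, which comes from oxidative C7″–O opening of a trans-phenylcoumaran; that ring is the 8–5′ ring of the biosynthesis and serves to hold C8″ and to mask the ring B phenol.
2. The butyrolactone comes from one hydride step that removes two oxazolidinone auxiliaries; the freed C9 alcohol closes onto the C9′ methyl ester, so the carbonyl sits on the unit that carries the side chain.
3. The phenylcoumaran comes from an auxiliary-directed 8–5′ phenoxyl radical cross-coupling of a ring B phenol (ring A benzylated) with an N-feruloyl oxazolidinone, followed by quinone methide ring closure.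
4. The C8–C8′ bond comes from an oxidative heterocoupling of an Evans imide enolate and an ester enolate, both made from dihydroferulic acid derivatives.
5. Ring order: the dihydrobenzofuran is formed first (step 6), the butyrolactone second (step 7), and the dihydrobenzofuran is opened again in step 8.

Labels: ring A is the aryl of the lactone C4 benzyl group, ring B the aryl of the C3 benzyl group, ring C the aryl of the ketone. Lignan locants are 7–9 (unit A), 7′–9′ (unit B) and 7″–9″ (unit C).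

Assumption 1: the presumed biosynthesis is 8–8′ coupling of two guaiacyl C6C3 units, reduction and lactone closure, then 8–5′ radical coupling with a third unit, phenylcoumaran closure and oxidative C7″–O opening.

Assumption 2: in step 6 the N-enoyl imide reacts in its silver-bridged syn s-cis form, so the bond forms anti to the auxiliary benzyl group; the auxiliary enantiomer for this imide is chosen to deliver the required C8″ configuration.

## Route

Step 1
Reactants: 1 3-[4-(benzyloxy)-3-methoxyphenyl]propanoic acid; 2 (4R)-4-benzyl-1,3-oxazolidin-2-one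
Product: 4 imide A = (4R)-4-benzyl-3-{3-[4-(benzyloxy)-3-methoxyphenyl]propanoyl}-1,3-oxazolidin-2-one, via mixed pivalic anhydride 3 (not isolated)
Conditions: PivCl (1.1 equiv), Et3N (2.5 equiv), THF, −20 °C, 1 h; then 2, LiCl (1.1 equiv), −20 °C → rt
Reagents that add atoms: none
Why: Mixed-anhydride N-acylation of the LiCl-activated oxazolidinone (standard loading of an Evans auxiliary); no stereocenter is formed.

Step 2
Reactants: 5 methyl 3-(4-hydroxy-3-methoxyphenyl)propanoate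
Product: 6 methyl 3-(4-{[tert-butyl(dimethyl)silyl]oxy}-3-methoxyphenyl)propanoate
Conditions: TBSCl (1.2 equiv), imidazole (2 equiv), DMF, rt
Reagents that add atoms: tert-butyl(chloro)dimethylsilane (TBSCl), CC(C)(C)[Si](C)(C)Cl
Why: Silyl ether protection of the phenol, which would otherwise be deprotonated and oxidized in step 3; no stereocenter is formed.

Step 3
Reactants: 4 imide A; 6 silyl-protected methyl dihydroferulate
Product: 7 methyl (3S)-4-[(4R)-4-benzyl-2-oxo-1,3-oxazolidin-3-yl]-3-{[4-(benzyloxy)-3-methoxyphenyl]methyl}-2-[(4-{[tert-butyl(dimethyl)silyl]oxy}-3-methoxyphenyl)methyl]-4-oxobutanoate (2S and 2R epimers, carried on together)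
Conditions: 4 (1 equiv), 6 (1.5 equiv), LDA (LiN(iPr)2, 2.6 equiv), THF, −78 °C; then Fe(acac)3 (acac = acetylacetonate, 2.6 equiv), −78 °C → rt
Reagents that add atoms: none
Why: Oxidative enolate heterocoupling (single-electron oxidation of the mixed lithium enolate aggregate by trivalent iron, the laboratory counterpart of the 8–8′ radical coupling), in which the bond forms on the imide enolate face away from the auxiliary benzyl group and sets C3 as S, while the ester α-carbon forms unselectively and is corrected in step 7.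

Step 4
Reactants: 7 heterocoupled silyl ether
Product: 8 methyl (3S)-4-[(4R)-4-benzyl-2-oxo-1,3-oxazolidin-3-yl]-3-{[4-(benzyloxy)-3-methoxyphenyl]methyl}-2-[(4-hydroxy-3-methoxyphenyl)methyl]-4-oxobutanoate (2S and 2R epimers)
Conditions: Bu4NF (1.1 equiv), AcOH (1.2 equiv), THF, 0 °C
Reagents that add atoms: none
Why: Fluoride-induced Si–O cleavage, buffered so that the imide and both α-carbons are untouched, frees the ring B phenol as the only phenol that can enter the radical coupling.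

Step 5
Reactants: 9 (E)-ferulic acid; 2a 4-benzyl-1,3-oxazolidin-2-one, used as whichever enantiomer delivers the (2R,3R)-dihydrobenzofuran in step 6
Product: 11 4-benzyl-3-[(2E)-3-(4-hydroxy-3-methoxyphenyl)prop-2-enoyl]-1,3-oxazolidin-2-one, via feruloyl pivalic anhydride 10 (not isolated)
Conditions: PivCl (1.0 equiv), Et3N (2.2 equiv), THF, −20 °C; then 2a (1.2 equiv), LiCl (1.2 equiv), −20 °C → rt
Reagents that add atoms: none
Why: Mixed-anhydride N-acylation in which the carboxylate is activated far faster than the un-ionized phenol; the E alkene is kept and no stereocenter is formed.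

Step 6
Reactants: 8 ring B phenol; 11 N-feruloyl oxazolidinone
Product: 13 methyl (3S)-4-[(4R)-4-benzyl-2-oxo-1,3-oxazolidin-3-yl]-2-{[(2R,3R)-3-[(4-benzyl-2-oxo-1,3-oxazolidin-3-yl)carbonyl]-2-(4-hydroxy-3-methoxyphenyl)-7-methoxy-2,3-dihydro-1-benzofuran-5-yl]methyl}-3-{[4-(benzyloxy)-3-methoxyphenyl]methyl}-4-oxobutanoate (C2 epimers of the butanoate), via quinone methide 12 (not isolated)
Conditions: Ag2O (2.5 equiv), CH2Cl2/acetone (4:1), rt, dark; 11 (2 equiv) added over 6 h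
Reagents that add atoms: none
Why: Proposed new method: Ag2O oxidizes both phenols to phenoxyl radicals, the ring B radical (only free ortho position, C5′) couples with C8″ of the feruloyl radical on the face away from the auxiliary benzyl group (new ring C3 = R with the chosen enantiomer of 11), and the re-aromatized ring B phenol closes the quinone methide to the more stable trans ring (C2 = R), the minor facial isomer being removed by chromatography after step 7; the closest known reactions are the Ag2O 8–5′ dehydrodimerization of ferulate esters and of ferulic amides carrying oxazolidinone or sultam auxiliaries, and the cross-coupling of monolignols with 4-alkylguaiacols.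

Step 7
Reactants: 13 phenylcoumaran bis-imide ester
Product: 16 trans-lactone = (3S,4S)-4-{[4-(benzyloxy)-3-methoxyphenyl]methyl}-3-{[(2R,3S)-2-(4-hydroxy-3-methoxyphenyl)-3-(hydroxymethyl)-7-methoxy-2,3-dihydro-1-benzofuran-5-yl]methyl}oxolan-2-one, via hydroxy ester 14 (not isolated), via lactone epimer mixture 15 (not isolated)
Conditions: NaBH4 (8 equiv), THF/H2O (4:1), 0 °C → rt; aq. NH4Cl, extraction; then DBU (1.5 equiv), toluene, 50 °C
Reagents that add atoms: none
Why: Borohydride removal of both oxazolidinones (imides react much faster than a methyl ester or a γ-lactone), spontaneous lactonization of the γ-hydroxy ester, then base equilibration of the lactone α-carbon to the more stable trans-3,4-dibenzyl lactone, which sets lactone C3 as S while C4 and both dihydrobenzofuran centers are retained.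

Step 8
Reactants: 16 trans-lactone phenylcoumaran
Product: 18 (3S,4S)-4-{[4-(benzyloxy)-3-methoxyphenyl]methyl}-3-({4-hydroxy-3-[(2S)-3-hydroxy-1-(4-hydroxy-3-methoxyphenyl)-1-oxopropan-2-yl]-5-methoxyphenyl}methyl)oxolan-2-one, via cyclic hemiketal 17 (not isolated)
Conditions: DDQ (1.05 equiv), MeCN/aq. phosphate buffer pH 7 (5:1), 0 °C, 30 min; sodium ascorbate quench
Reagents that add atoms: water, O
Why: Proposed new method: DDQ abstracts hydride from the doubly activated dihydrobenzofuran C2–H (p-hydroxybenzylic and α-oxygenated), water adds to the cation and the cyclic hemiketal opens to the aryl ketone and the ring B phenol without touching C3, which becomes the S α-carbon of the ketone; the closest known reactions are DDQ cleavage of p-methoxybenzyl ethers in wet solvent and DDQ oxidation of p-hydroxybenzylic positions in lignin models.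

Step 9
Reactants: 18 ring A benzyl ether of the target
Product: 19 (3S,4S)-3-({4-hydroxy-3-[(2S)-3-hydroxy-1-(4-hydroxy-3-methoxyphenyl)-1-oxopropan-2-yl]-5-methoxyphenyl}methyl)-4-[(4-hydroxy-3-methoxyphenyl)methyl]oxolan-2-one
Conditions: H2 (1 atm), 10% Pd/C, EtOAc, rt, 1 h
Reagents that add atoms: none
Why: Neutral hydrogenolysis of the aryl benzyl ether is much faster than reduction of the p-hydroxyaryl ketone and leaves the acid- and base-sensitive α-aryl-β-hydroxy ketone center untouched.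

## Compound list

1 | 3-[4-(benzyloxy)-3-methoxyphenyl]propanoic acid | COc1cc(CCC(=O)O)ccc1OCc1ccccc1 | starting material
2 | (4R)-4-benzyl-1,3-oxazolidin-2-one | O=C1N[C@H](Cc2ccccc2)CO1 | starting material
2a | 4-benzyl-1,3-oxazolidin-2-one (one enantiomer; hand of this auxiliary not drawn here or on unit C of 11, 12, 13 and F3) | O=C1NC(Cc2ccccc2)CO1 | starting material
3 | 3-[4-(benzyloxy)-3-methoxyphenyl]propanoic pivalic anhydride | COc1cc(CCC(=O)OC(=O)C(C)(C)C)ccc1OCc1ccccc1 | intermediate (not isolated)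
4 | (4R)-4-benzyl-3-{3-[4-(benzyloxy)-3-methoxyphenyl]propanoyl}-1,3-oxazolidin-2-one | COc1cc(CCC(=O)N2[C@H](Cc3ccccc3)COC2=O)ccc1OCc1ccccc1 | intermediate
5 | methyl 3-(4-hydroxy-3-methoxyphenyl)propanoate | COC(=O)CCc1ccc(O)c(OC)c1 | starting material
6 | methyl 3-(4-{[tert-butyl(dimethyl)silyl]oxy}-3-methoxyphenyl)propanoate | COC(=O)CCc1ccc(O[Si](C)(C)C(C)(C)C)c(OC)c1 | intermediate
7 | methyl (3S)-4-[(4R)-4-benzyl-2-oxo-1,3-oxazolidin-3-yl]-3-{[4-(benzyloxy)-3-methoxyphenyl]methyl}-2-[(4-{[tert-butyl(dimethyl)silyl]oxy}-3-methoxyphenyl)methyl]-4-oxobutanoate, C2 epimers | COc1cc(C[C@H](C(=O)N2[C@H](Cc3ccccc3)COC2=O)C(Cc2ccc(O[Si](C)(C)C(C)(C)C)c(OC)c2)C(=O)OC)ccc1OCc1ccccc1 | intermediate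
8 | methyl (3S)-4-[(4R)-4-benzyl-2-oxo-1,3-oxazolidin-3-yl]-3-{[4-(benzyloxy)-3-methoxyphenyl]methyl}-2-[(4-hydroxy-3-methoxyphenyl)methyl]-4-oxobutanoate, C2 epimers | COc1cc(C[C@H](C(=O)N2[C@H](Cc3ccccc3)COC2=O)C(Cc2ccc(O)c(OC)c2)C(=O)OC)ccc1OCc1ccccc1 | intermediate
9 | (2E)-3-(4-hydroxy-3-methoxyphenyl)prop-2-enoic acid (ferulic acid) | COc1cc(/C=C/C(=O)O)ccc1O | starting material
10 | (2E)-3-(4-hydroxy-3-methoxyphenyl)prop-2-enoic pivalic anhydride | COc1cc(/C=C/C(=O)OC(=O)C(C)(C)C)ccc1O | intermediate (not isolated)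
11 | 4-benzyl-3-[(2E)-3-(4-hydroxy-3-methoxyphenyl)prop-2-enoyl]-1,3-oxazolidin-2-one | COc1cc(/C=C/C(=O)N2C(Cc3ccccc3)COC2=O)ccc1O | intermediate
12 | quinone methide of the 8–5′ coupling: 8 carrying at ring B C5′ a (2S)-1-(4-benzyl-2-oxo-1,3-oxazolidin-3-yl)-3-(3-methoxy-4-oxocyclohexa-2,5-dien-1-ylidene)-1-oxopropan-2-yl group; C2 epimers of the butanoate, exocyclic alkene geometry not fixed | COc1cc(C[C@H](C(=O)N2[C@H](Cc3ccccc3)COC2=O)C(Cc2cc(OC)c(O)c([C@@H](C(=O)N3C(Cc4ccccc4)COC3=O)C=C3C=CC(=O)C(OC)=C3)c2)C(=O)OC)ccc1OCc1ccccc1 | intermediate (not isolated)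
13 | methyl (3S)-4-[(4R)-4-benzyl-2-oxo-1,3-oxazolidin-3-yl]-2-{[(2R,3R)-3-[(4-benzyl-2-oxo-1,3-oxazolidin-3-yl)carbonyl]-2-(4-hydroxy-3-methoxyphenyl)-7-methoxy-2,3-dihydro-1-benzofuran-5-yl]methyl}-3-{[4-(benzyloxy)-3-methoxyphenyl]methyl}-4-oxobutanoate, C2 epimers of the butanoate | COc1cc(C[C@H](C(=O)N2[C@H](Cc3ccccc3)COC2=O)C(Cc2cc(OC)c3O[C@@H](c4ccc(O)c(OC)c4)[C@H](C(=O)N4C(Cc5ccccc5)COC4=O)c3c2)C(=O)OC)ccc1OCc1ccccc1 | intermediate
14 | methyl (3S)-3-{[4-(benzyloxy)-3-methoxyphenyl]methyl}-4-hydroxy-2-{[(2R,3S)-2-(4-hydroxy-3-methoxyphenyl)-3-(hydroxymethyl)-7-methoxy-2,3-dihydro-1-benzofuran-5-yl]methyl}butanoate, C2 epimers | COc1cc(C[C@H](CO)C(Cc2cc(OC)c3O[C@@H](c4ccc(O)c(OC)c4)[C@H](CO)c3c2)C(=O)OC)ccc1OCc1ccccc1 | intermediate (not isolated)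
15 | (4S)-4-{[4-(benzyloxy)-3-methoxyphenyl]methyl}-3-{[(2R,3S)-2-(4-hydroxy-3-methoxyphenyl)-3-(hydroxymethyl)-7-methoxy-2,3-dihydro-1-benzofuran-5-yl]methyl}oxolan-2-one, mixture of 3S (trans) and 3R (cis) | COc1cc(C[C@@H]2COC(=O)C2Cc2cc(OC)c3O[C@@H](c4ccc(O)c(OC)c4)[C@H](CO)c3c2)ccc1OCc1ccccc1 | intermediate (not isolated)
16 | (3S,4S)-4-{[4-(benzyloxy)-3-methoxyphenyl]methyl}-3-{[(2R,3S)-2-(4-hydroxy-3-methoxyphenyl)-3-(hydroxymethyl)-7-methoxy-2,3-dihydro-1-benzofuran-5-yl]methyl}oxolan-2-one | COc1cc(C[C@@H]2COC(=O)[C@H]2Cc2cc(OC)c3O[C@@H](c4ccc(O)c(OC)c4)[C@H](CO)c3c2)ccc1OCc1ccccc1 | intermediate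
17 | (3S,4S)-4-{[4-(benzyloxy)-3-methoxyphenyl]methyl}-3-{[(3S)-2-hydroxy-2-(4-hydroxy-3-methoxyphenyl)-3-(hydroxymethyl)-7-methoxy-2,3-dihydro-1-benzofuran-5-yl]methyl}oxolan-2-one, both C2 epimers of the hemiketal | COc1cc(C[C@@H]2COC(=O)[C@H]2Cc2cc(OC)c3OC(O)(c4ccc(O)c(OC)c4)[C@H](CO)c3c2)ccc1OCc1ccccc1 | intermediate (not isolated)
18 | (3S,4S)-4-{[4-(benzyloxy)-3-methoxyphenyl]methyl}-3-({4-hydroxy-3-[(2S)-3-hydroxy-1-(4-hydroxy-3-methoxyphenyl)-1-oxopropan-2-yl]-5-methoxyphenyl}methyl)oxolan-2-one | COc1cc(C[C@@H]2COC(=O)[C@H]2Cc2cc(OC)c(O)c([C@@H](CO)C(=O)c3ccc(O)c(OC)c3)c2)ccc1OCc1ccccc1 | intermediate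
19 | (3S,4S)-3-({4-hydroxy-3-[(2S)-3-hydroxy-1-(4-hydroxy-3-methoxyphenyl)-1-oxopropan-2-yl]-5-methoxyphenyl}methyl)-4-[(4-hydroxy-3-methoxyphenyl)methyl]oxolan-2-one | COc1cc(C[C@@H]2COC(=O)[C@H]2Cc2cc(OC)c(O)c([C@@H](CO)C(=O)c3ccc(O)c(OC)c3)c2)ccc1O | target

## Step count and fallbacks

Total steps: 9. Longest linear sequence: 7 (steps 1, 3, 4, 6, 7, 8, 9; the same length from 5 through step 2).

The three steps most likely to fail are steps 3, 6 and 8.

**Step 3 (heterocoupling gives mainly homodimers or low conversion).** The C8–C8′ bond is then made by a polar alkylation instead of an oxidative coupling. The fallback sets out from 6. Enolate hydroxylation (LDA, THF, −78 °C; then 2-(phenylsulfonyl)-3-phenyloxaziridine) gives racemic methyl 3-(4-{[tert-butyl(dimethyl)silyl]oxy}-3-methoxyphenyl)-2-hydroxypropanoate F1. Tf2O and 2,6-lutidine (CH2Cl2, −40 °C) convert it into methyl 3-(4-{[tert-butyl(dimethyl)silyl]oxy}-3-methoxyphenyl)-2-{[(trifluoromethyl)sulfonyl]oxy}propanoate F2. The sodium enolate of 4 (NaN(SiMe3)2, THF, −78 °C) displaces the triflate by SN2, again anti to the auxiliary benzyl group as in Evans alkylations. This gives 7 as the same epimer mixture at the ester α-carbon, and the route is rejoined at 7.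

**Step 6 (cross-coupling on the advanced phenol 8 is inefficient).** The 8–5′ ring is then built first on a cheap phenol that can be used in large excess, and the 8–8′ bond is made afterwards. The fallback sets out from 11 (the enantiomer that gives the 2R,3R ring) and 5. Ag2O in CH2Cl2 with 5 in fivefold excess gives methyl 3-[(2R,3R)-3-[(4-benzyl-2-oxo-1,3-oxazolidin-3-yl)carbonyl]-2-(4-hydroxy-3-methoxyphenyl)-7-methoxy-2,3-dihydro-1-benzofuran-5-yl]propanoate F3. NaBH4 in THF/H2O removes the auxiliary and gives methyl 3-[(2R,3S)-2-(4-hydroxy-3-methoxyphenyl)-3-(hydroxymethyl)-7-methoxy-2,3-dihydro-1-benzofuran-5-yl]propanoate F4, which can be upgraded by crystallization. TBSCl and imidazole give methyl 3-[(2R,3S)-2-(4-{[tert-butyl(dimethyl)silyl]oxy}-3-methoxyphenyl)-3-({[tert-butyl(dimethyl)silyl]oxy}methyl)-7-methoxy-2,3-dihydro-1-benzofuran-5-yl]propanoate F5. Heterocoupling of F5 with 4 under the conditions of step 3 gives methyl (3S)-4-[(4R)-4-benzyl-2-oxo-1,3-oxazolidin-3-yl]-3-{[4-(benzyloxy)-3-methoxyphenyl]methyl}-2-{[(2R,3S)-2-(4-{[tert-butyl(dimethyl)silyl]oxy}-3-methoxyphenyl)-3-({[tert-butyl(dimethyl)silyl]oxy}methyl)-7-methoxy-2,3-dihydro-1-benzofuran-5-yl]methyl}-4-oxobutanoate F6. NaBH4 and then DBU, as in step 7, give (3S,4S)-4-{[4-(benzyloxy)-3-methoxyphenyl]methyl}-3-{[(2R,3S)-2-(4-{[tert-butyl(dimethyl)silyl]oxy}-3-methoxyphenyl)-3-({[tert-butyl(dimethyl)silyl]oxy}methyl)-7-methoxy-2,3-dihydro-1-benzofuran-5-yl]methyl}oxolan-2-one F7. Bu4NF buffered by AcOH removes both silyl groups and gives 16, where the route is rejoined.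

**Step 8 (the C2 cation loses the C3 proton and gives the 2-arylbenzofuran faster than it takes up water).** The cation is then captured intramolecularly by a neighboring ester. The fallback sets out from 16. Lipase-catalysed acetylation of the primary alcohol only (Candida antarctica lipase B, vinyl acetate, THF) gives [(2R,3S)-5-{[(3S,4S)-4-{[4-(benzyloxy)-3-methoxyphenyl]methyl}-2-oxooxolan-3-yl]methyl}-2-(4-hydroxy-3-methoxyphenyl)-7-methoxy-2,3-dihydro-1-benzofuran-3-yl]methyl acetate F8. DDQ in MeCN/aqueous pH 7 buffer then proceeds through a six-membered dioxanylium ion, formed by the acetate carbonyl and opened by water. It gives (2S)-2-[5-{[(3S,4S)-4-{[4-(benzyloxy)-3-methoxyphenyl]methyl}-2-oxooxolan-3-yl]methyl}-2-hydroxy-3-methoxyphenyl]-3-(4-hydroxy-3-methoxyphenyl)-3-oxopropyl acetate F9, which is kept at pH 7 or below because it can eliminate acetic acid. The same lipase in phosphate buffer pH 7/acetone removes the acetate without base and gives 18, where the route is rejoined.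

## Further compounds

F1 | step 3 | methyl 3-(4-{[tert-butyl(dimethyl)silyl]oxy}-3-methoxyphenyl)-2-hydroxypropanoate (racemic) | COC(=O)C(O)Cc1ccc(O[Si](C)(C)C(C)(C)C)c(OC)c1
F2 | step 3 | methyl 3-(4-{[tert-butyl(dimethyl)silyl]oxy}-3-methoxyphenyl)-2-{[(trifluoromethyl)sulfonyl]oxy}propanoate (racemic) | COC(=O)C(OS(=O)(=O)C(F)(F)F)Cc1ccc(O[Si](C)(C)C(C)(C)C)c(OC)c1
F3 | step 6 | methyl 3-[(2R,3R)-3-[(4-benzyl-2-oxo-1,3-oxazolidin-3-yl)carbonyl]-2-(4-hydroxy-3-methoxyphenyl)-7-methoxy-2,3-dihydro-1-benzofuran-5-yl]propanoate | COC(=O)CCc1cc(OC)c2O[C@@H](c3ccc(O)c(OC)c3)[C@H](C(=O)N3C(Cc4ccccc4)COC3=O)c2c1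
F4 | step 6 | methyl 3-[(2R,3S)-2-(4-hydroxy-3-methoxyphenyl)-3-(hydroxymethyl)-7-methoxy-2,3-dihydro-1-benzofuran-5-yl]propanoate | COC(=O)CCc1cc(OC)c2O[C@@H](c3ccc(O)c(OC)c3)[C@H](CO)c2c1
F5 | step 6 | methyl 3-[(2R,3S)-2-(4-{[tert-butyl(dimethyl)silyl]oxy}-3-methoxyphenyl)-3-({[tert-butyl(dimethyl)silyl]oxy}methyl)-7-methoxy-2,3-dihydro-1-benzofuran-5-yl]propanoate | COC(=O)CCc1cc(OC)c2O[C@@H](c3ccc(O[Si](C)(C)C(C)(C)C)c(OC)c3)[C@H](CO[Si](C)(C)C(C)(C)C)c2c1
F6 | step 6 | methyl (3S)-4-[(4R)-4-benzyl-2-oxo-1,3-oxazolidin-3-yl]-3-{[4-(benzyloxy)-3-methoxyphenyl]methyl}-2-{[(2R,3S)-2-(4-{[tert-butyl(dimethyl)silyl]oxy}-3-methoxyphenyl)-3-({[tert-butyl(dimethyl)silyl]oxy}methyl)-7-methoxy-2,3-dihydro-1-benzofuran-5-yl]methyl}-4-oxobutanoate, C2 epimers | COc1cc(C[C@H](C(=O)N2[C@H](Cc3ccccc3)COC2=O)C(Cc2cc(OC)c3O[C@@H](c4ccc(O[Si](C)(C)C(C)(C)C)c(OC)c4)[C@H](CO[Si](C)(C)C(C)(C)C)c3c2)C(=O)OC)ccc1OCc1ccccc1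
F7 | step 6 | (3S,4S)-4-{[4-(benzyloxy)-3-methoxyphenyl]methyl}-3-{[(2R,3S)-2-(4-{[tert-butyl(dimethyl)silyl]oxy}-3-methoxyphenyl)-3-({[tert-butyl(dimethyl)silyl]oxy}methyl)-7-methoxy-2,3-dihydro-1-benzofuran-5-yl]methyl}oxolan-2-one | COc1cc(C[C@@H]2COC(=O)[C@H]2Cc2cc(OC)c3O[C@@H](c4ccc(O[Si](C)(C)C(C)(C)C)c(OC)c4)[C@H](CO[Si](C)(C)C(C)(C)C)c3c2)ccc1OCc1ccccc1
F8 | step 8 | [(2R,3S)-5-{[(3S,4S)-4-{[4-(benzyloxy)-3-methoxyphenyl]methyl}-2-oxooxolan-3-yl]methyl}-2-(4-hydroxy-3-methoxyphenyl)-7-methoxy-2,3-dihydro-1-benzofuran-3-yl]methyl acetate | COc1cc(C[C@@H]2COC(=O)[C@H]2Cc2cc(OC)c3O[C@@H](c4ccc(O)c(OC)c4)[C@H](COC(C)=O)c3c2)ccc1OCc1ccccc1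
F9 | step 8 | (2S)-2-[5-{[(3S,4S)-4-{[4-(benzyloxy)-3-methoxyphenyl]methyl}-2-oxooxolan-3-yl]methyl}-2-hydroxy-3-methoxyphenyl]-3-(4-hydroxy-3-methoxyphenyl)-3-oxopropyl acetate | COc1cc(C[C@@H]2COC(=O)[C@H]2Cc2cc(OC)c(O)c([C@@H](COC(C)=O)C(=O)c3ccc(O)c(OC)c3)c2)ccc1OCc1ccccc1
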